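**Retrosynthetic overview**

1. Target 11 is the trans-(2R,3S)-3-acyloxy-2-isopropenyl-2,3-dihydrobenzofuran (5-acetyl, 6-methoxy) esterified with (Z)-2-(acetoxymethyl)but-2-enoic acid. Both C–O bonds at the new stereocentres (O1–C2 and C3–O-acyl) are cut at once, giving the phenolic (E)-aryl diene 5 and the acid 10.
2. In the forward direction this is an enantioselective oxidative acyloxy-etherification of the diene on divalent palladium. It closes the dihydrofuran ring in the last step (the only ring made; the benzene ring is bought) and sets both stereocentres.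
3. 5 comes from aryl iodide 2 and (E)-dienyl boronate 4 (Suzuki–Miyaura); 2 from ketophenol 1 (iodination); 4 from enyne 3 (hydroboration).
4. 10 comes from tert-butyl ester 9, and 9 from tert-butyl but-2-ynoate 6 (syn-hydroalumination, formaldehyde, acetylation), which fixes the Z alkene.

Assumption: 1, 3 and 6 are taken as catalogue chemicals, and the SMILES is read as the (2R,3S)-trans dihydrobenzofuran with a Z side-chain alkene.

**Route**

Step 1
Reactants: 1 1-(4-hydroxy-2-methoxyphenyl)ethan-1-one
Product: 2 1-(4-hydroxy-5-iodo-2-methoxyphenyl)ethan-1-one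
Conditions: NIS (1.05 equiv), TsOH·H2O (10 mol%), MeCN, 0 °C → rt
Reagents that add atoms: N-iodosuccinimide, O=C1CCC(=O)N1I
Why: Electrophilic aromatic iodination goes to C5, which is ortho to the free hydroxyl and para to the methoxy group and is less hindered than C3 between the two oxygen substituents.

Step 2
Reactants: 3 2-methylbut-1-en-3-yne
Product: 4 (E)-4,4,5,5-tetramethyl-2-(3-methylbuta-1,3-dien-1-yl)-1,3,2-dioxaborolane
Conditions: pinacolborane (1.0 equiv), 3 (1.5 equiv), Cp2Zr(H)Cl (5 mol%), Et3N (10 mol%), neat, sealed tube, 40 °C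
Reagents that add atoms: pinacolborane, [H]B1OC(C)(C)C(C)(C)O1
Why: Zirconocene-hydride-catalysed syn, anti-Markovnikov hydroboration of the terminal alkyne leaves the 1,1-disubstituted alkene alone and fixes the E geometry.

Step 3
Reactants: 2 1-(4-hydroxy-5-iodo-2-methoxyphenyl)ethan-1-one; 4 (E)-4,4,5,5-tetramethyl-2-(3-methylbuta-1,3-dien-1-yl)-1,3,2-dioxaborolane
Product: 5 1-{4-hydroxy-2-methoxy-5-[(1E)-3-methylbuta-1,3-dien-1-yl]phenyl}ethan-1-one
Conditions: Pd(dppf)Cl2 (3 mol%), K3PO4 (3 equiv), 1,4-dioxane/H2O (4:1), 60 °C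
Reagents that add atoms: none
Why: Suzuki–Miyaura coupling proceeds with retention of the E alkene geometry; aryl iodides with a free ortho-hydroxyl couple under aqueous phosphate and the ketone is inert.

Step 4
Reactants: 6 tert-butyl but-2-ynoate
Product: 9 tert-butyl (2Z)-2-[(acetyloxy)methyl]but-2-enoate, via α-alumino enoate 7 (not isolated), via aluminium alkoxide 8 (not isolated)
Conditions: i-Bu2AlH (1.2 equiv), HMPA (2.4 equiv), THF, 0 °C; then 6, 0 °C, 1 h; CH2O (gas, from cracked paraformaldehyde), 0 °C → rt; then pyridine, Ac2O, 0 °C → rt; aq. potassium sodium tartrate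
Reagents that add atoms: formaldehyde, C=O; acetic anhydride, CC(=O)OC(C)=O
Why: Conjugate syn-hydroalumination of the ynoate puts H and Al cis, the α-alumino enoate adds to formaldehyde with retention so that the methyl group ends cis to the ester (Z, angelate-type), and the aluminium alkoxide is acetylated in the flask as in a reductive acetylation.

Step 5
Reactants: 9 tert-butyl (2Z)-2-[(acetyloxy)methyl]but-2-enoate
Product: 10 (2Z)-2-[(acetyloxy)methyl]but-2-enoic acid
Conditions: CF3CO2H/CH2Cl2 (1:4), 0 °C, 2 h
Reagents that add atoms: none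
Why: Acidolysis of the tert-butyl ester (loss of isobutene) at 0 °C leaves the primary acetate and the Z-trisubstituted alkene untouched.

Step 6
Reactants: 5 1-{4-hydroxy-2-methoxy-5-[(1E)-3-methylbuta-1,3-dien-1-yl]phenyl}ethan-1-one; 10 (2Z)-2-[(acetyloxy)methyl]but-2-enoic acid
Product: 11 (2R,3S)-5-acetyl-6-methoxy-2-(prop-1-en-2-yl)-2,3-dihydro-1-benzofuran-3-yl (2Z)-2-[(acetyloxy)methyl]but-2-enoate
Conditions: 5 (1.0 equiv), 10 (2.0 equiv), Pd(dba)2 (10 mol%), (S)-t-Bu-PyOx (12 mol%), 2,6-dimethyl-1,4-benzoquinone (1.5 equiv), 3 Å molecular sieves, THF, 25 °C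
Reagents that add atoms: none
Why: Proposed new method: enantioselective oxidative 1,2-acyloxy-etherification of a 1-aryl-1,3-diene by a free carboxylic acid and the ortho-phenol; the (t-Bu-PyOx)-bound divalent palladium carboxylate formed from Pd(dba)2, the quinone and 10 binds the diene, the carboxylate adds anti at the aryl-bearing terminus (the styrene-type position, the only one that leads to a five-membered ring) and sets C3, the resulting 2-methyl-η3-allyl has a CH2 end and so exchanges faces by η3–η1–η3, and the phenoxide then attacks the internal allyl carbon in the ligand-controlled, ring-closing C–O bond formation, trans to the acyloxy group (the cis transition state eclipses ester and isopropenyl), which gives (2R,3S); acyloxypalladation is reversible by β-acyloxy elimination, so a mismatched C3 epimer can return to 5, and the zerovalent palladium released is re-oxidised by the quinone and 10; the closest known reaction types are the palladium/benzoquinone diacyloxylation and intramolecular oxy-acyloxylation of 1,3-dienes and the enantioselective heteroannulation of 1,3-dienes with ortho-halophenols, whose ring closure passes through the same kind of 2-methylallyl palladium phenoxide.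

**Compound list**

1 | 1-(4-hydroxy-2-methoxyphenyl)ethan-1-one | CC(=O)c1ccc(O)cc1OC | starting material
2 | 1-(4-hydroxy-5-iodo-2-methoxyphenyl)ethan-1-one | CC(=O)c1cc(I)c(O)cc1OC | intermediate
3 | 2-methylbut-1-en-3-yne | C=C(C)C#C | starting material
4 | (E)-4,4,5,5-tetramethyl-2-(3-methylbuta-1,3-dien-1-yl)-1,3,2-dioxaborolane | C=C(C)/C=C/B1OC(C)(C)C(C)(C)O1 | intermediate
5 | 1-{4-hydroxy-2-methoxy-5-[(1E)-3-methylbuta-1,3-dien-1-yl]phenyl}ethan-1-one | CC(=O)c1cc(/C=C/C(C)=C)c(O)cc1OC | intermediate
6 | tert-butyl but-2-ynoate | CC#CC(=O)OC(C)(C)C | starting material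
7 | tert-butyl (2E)-2-[bis(2-methylpropyl)alumanyl]but-2-enoate (methyl cis to the ester) | C/C=C(\C(=O)OC(C)(C)C)[Al](CC(C)C)CC(C)C | intermediate
8 | tert-butyl (2Z)-2-({[bis(2-methylpropyl)alumanyl]oxy}methyl)but-2-enoate | C/C=C(\C(=O)OC(C)(C)C)CO[Al](CC(C)C)CC(C)C | intermediate
9 | tert-butyl (2Z)-2-[(acetyloxy)methyl]but-2-enoate | C/C=C(\C(=O)OC(C)(C)C)COC(C)=O | intermediate
10 | (2Z)-2-[(acetyloxy)methyl]but-2-enoic acid | C/C=C(\C(=O)O)COC(C)=O | intermediate
11 | (2R,3S)-5-acetyl-6-methoxy-2-(prop-1-en-2-yl)-2,3-dihydro-1-benzofuran-3-yl (2Z)-2-[(acetyloxy)methyl]but-2-enoate (2,3-trans) | C=C(C)[C@H]1Oc2cc(OC)c(C(C)=O)cc2[C@@H]1OC(=O)/C(=C\C)COC(C)=O | target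

**Step count**

Total steps: 6. Longest linear sequence: 3 steps (1 → 2 → 5 → 11; the branch 6 → 9 → 10 → 11 is equally long).

**Steps most likely to fail**

Step 6 (the proposed new step). Possible failures are:
- acyloxylation at the CH2 terminus, leading to a 2H-chromene;
- Wacker-type closure to the 2-isopropenylbenzofuran;
- bis-acyloxylation without ring closure;
- Diels–Alder reaction of 5 with the quinone, which is why the 2,6-dimethyl quinone is used;
- ionisation of the allylic acetate of 10 by zerovalent palladium;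
- low ee or dr.

The sense of induction of the (S)-ligand is a working choice; if the antipode forms, the (R)-ligand is used.

Fallback with known chemistry, setting out from 5 and coming back at 11. Compound 5 is silylated (i-Pr3SiCl, imidazole, DMF) to the triisopropylsilyl ether F1. Shi epoxidation with the enantiomer of the D-fructose-derived ketone (KHSO5, K2CO3, MeCN/dimethoxymethane/H2O, 0 °C) is selective for the trans-disubstituted styrenyl alkene over the 1,1-disubstituted one and gives the (2S,3S)-vinyl epoxide F2. Bu4NF in THF at 0 °C removes the silyl group, and the phenoxide opens the epoxide at the allylic carbon with inversion to give the trans-(2R,3S)-alcohol F3. Acid 10 is converted with 1-chloro-N,N,2-trimethylprop-1-en-1-amine in CH2Cl2 into the acid chloride F4, which acylates F3 (pyridine, CH2Cl2, 0 °C) without touching the Z alkene and gives 11.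

Step 4. The α-alumino enoate can lose its geometry through the aluminium allenolate, formaldehyde can oligomerise, and the acetylation in the flask may be incomplete.

Fallback setting out from 6 and coming back at 9. Syn-hydrostannation of 6 (Bu3SnH, Pd(PPh3)4, THF, 0 °C) gives the α-stannyl enoate F5. Iododestannylation with retention (I2, CH2Cl2, 0 °C) gives the α-iodo enoate F6. Stille hydroxymethylation (Bu3SnCH2OH, Pd(PPh3)4, 1,4-dioxane, 80 °C) gives the Z-hydroxymethyl enoate F7, and Ac2O/pyridine at 0 °C gives 9.

Step 3. The dienyl boronate can protodeboronate or polymerise, the free ortho-iodophenol can couple sluggishly, and warm basic conditions could isomerise 5 towards the 2,2-dimethylchromene.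

Fallback setting out from 1 and coming back at 5; it needs neither 2 nor 4. Ortho-formylation of 1 (hexamethylenetetramine, CF3CO2H, 80 °C, then aq. HCl) gives the salicylaldehyde F8. Horner–Wadsworth–Emmons olefination with diethyl (2-methylprop-2-en-1-yl)phosphonate (NaH, 2.2 equiv, THF, 0 °C → rt) gives the E diene 5 at room temperature, and the minor Z isomer is removed by chromatography.

**Further compounds**

F1 | step 6 | 1-{2-methoxy-5-[(1E)-3-methylbuta-1,3-dien-1-yl]-4-[tri(propan-2-yl)silyloxy]phenyl}ethan-1-one | CC(=O)c1cc(/C=C/C(C)=C)c(O[Si](C(C)C)(C(C)C)C(C)C)cc1OC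
F2 | step 6 | 1-{2-methoxy-5-[(2S,3S)-3-(prop-1-en-2-yl)oxiran-2-yl]-4-[tri(propan-2-yl)silyloxy]phenyl}ethan-1-one (trans epoxide) | CC(=C)[C@@H]1O[C@H]1c2cc(C(C)=O)c(OC)cc2O[Si](C(C)C)(C(C)C)C(C)C
F3 | step 6 | 1-[(2R,3S)-3-hydroxy-6-methoxy-2-(prop-1-en-2-yl)-2,3-dihydro-1-benzofuran-5-yl]ethan-1-one (2,3-trans) | C=C(C)[C@H]1Oc2cc(OC)c(C(C)=O)cc2[C@@H]1O
F4 | step 6 | (2Z)-2-[(acetyloxy)methyl]but-2-enoyl chloride | C/C=C(\C(Cl)=O)COC(C)=O
F5 | step 4 | tert-butyl (2E)-2-(tributylstannyl)but-2-enoate (methyl cis to the ester) | C/C=C(\C(=O)OC(C)(C)C)[Sn](CCCC)(CCCC)CCCC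
F6 | step 4 | tert-butyl (2E)-2-iodobut-2-enoate (methyl cis to the ester) | C/C=C(\C(=O)OC(C)(C)C)I
F7 | step 4 | tert-butyl (2Z)-2-(hydroxymethyl)but-2-enoate | C/C=C(\C(=O)OC(C)(C)C)CO
F8 | step 3 | 5-acetyl-2-hydroxy-4-methoxybenzaldehyde | CC(=O)c1cc(C=O)c(O)cc1OC
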